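Sunday's run at 16 h stands higher than Thursday's at 31 h, although the products of catalyst charged and hours nearly match, at a ratio of 1.03.

| flask | substrate | partner | free catalyst | time |
|---|---|---|---|---|
| Thursday's | 250 mM | 500 mM | 0.500 mM |  |
| Wednesday's | 100 mM | 350 mM | 0.500 mM |  |
| Tuesday's | 120 mM | 500 mM | 0.500 mM |  |
| Sunday's | 250 mM | 500 mM | 1.00 mM |  |
| Friday's | 250 mM | 500 mM | 0.500 mM | 78 h |

- Thursday's run (time / h: [target] / mM): 1.8: 14.8; 5.3: 27.7; 10: 49.8; 16: 67.1; 23: 85.0; 31: 92.7
- Wednesday's run (time / h: [target] / mM): 1.8: 4.1; 5.3: 7.9; 10: 17.8; 16: 22.9; 23: 30.0; 31: 39.8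
- Tuesday's run (time / h: [target] / mM): 1.8: 5.1; 5.3: 14.9; 10: 26.4; 16: 36.7; 23: 40.7; 31: 50.6
- Sunday's run (time / h: [target] / mM): 1.8: 24.4; 5.3: 58.3; 10: 82.4; 16: 106.6; 23: 122.5; 31: 125.4

(readings scatter by 2 mM)

- apparent order in [partner] of the starting rate, round the charge of the Thursday's run (the rate where two percent of its substrate have turned into target)
- apparent order in [substrate] of the starting rate, round the charge of the Thursday's run (the rate where two percent of its substrate have turned into target) (one fixed amount of target, the same in the runs compared)
- target in the Friday's run at 78 h, as a share of the substrate charged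

- Overall: substrate + partner -> target, with free catalyst as catalyst.
- Constant volume, constant temperature.
- What is held in complexes is read along with the free species.
- An order is taken over about fifteen percent of the charge, up and down.

Why compare them by that product? Call it catalyst-time, the axis of Selwyn's test. If equal catalyst-time gave equal target, the two runs would nearly agree.

Do they? No. The gap is 13.9 mM, larger than the scatter of 2 mM.

What might open it? My reading is a pseudo-first-order drain on target that runs on hours, not on catalyst-time. With twice the catalyst in Sunday's run, Thursday's run spends twice the hours at each stage. Its extra target-hours therefore equal Sunday's own, which the trapezium rule puts at 63.9 M·min. Dividing the gap by this gives the clock loss, the share of target lost per hour: 0.0131 h⁻¹.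

And Friday's run, which repeats Thursday's charge? Between 23 h and 31 h, Sunday's net slope plus its clock loss gives a gross rate of 1.98 mM h⁻¹. Thursday's charge reaches that catalyst-time near the middle of the remaining hours, at a gross rate of 0.991 mM h⁻¹, half of Sunday's.

Isn't that slope mostly scatter? Partly, so my figure is rough. The clock loss on 92.7 mM is 1.21 mM h⁻¹, faster than that gross rate, so I expect 82.4 mM, or 32.9%, at 78 h.

The forecast differs. It gives 0.8 for the order in [partner], 1 for the order in [substrate] and 49% for Friday's run, which it places “just under the ceiling”.

The simulation gives 0.82 for the order in [partner], 0.69 for the order in [substrate] and 39.6% for Friday's run, which is 98.9 mM, above my figure and below the forecast's.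

free catalyst + substrate ⇌ catalyst-substrate complex (280.4 L mol⁻¹ h⁻¹, 90.00 h⁻¹); catalyst-substrate complex + partner → target + free catalyst (76.32 L mol⁻¹ h⁻¹); 2 free catalyst → 2 spent catalyst (42.12 L mol⁻¹ h⁻¹); target + partner → side product (0.03179 L mol⁻¹ h⁻¹) At the clock loss, that amount of target in Friday's run sheds 1.30 mM h⁻¹. In Sunday's run, target came to a quarter of the substrate charged at 6.37 h. Thursday's extra target-hours up to that stage, taken as a triangle, put it 0.901 h behind twice that time, at 13.6 h; Thursday's run reached that stage at 13.7 h.

The readings were computed for substances that don't exist, and the scatter is random.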